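Ring A is cut at C2–C3 and read as three simple pieces. C3–C4(CH3)2 is an isobutyrate ester. C5–C10(CH3) is the β,α-carbon pair of a 2-methylcyclohexenone that becomes ring B. The unsubstituted C1–C2 bridge is phenyl vinyl sulfone. In one flask the ester enolate adds to C5 of 6-methylcarvone, the C10 enolate so formed adds to the vinyl sulfone, and the C2 sulfonyl carbanion closes ring A on the C3 ester. Three C–C bonds, the C10 quaternary centre and the trans ring fusion arise from a monocyclic enone. The isopropenyl group only steers and is then excised; C9 is homologated, C8 hydrated and C11 farnesylated.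

Key step: step 2

Remark: drimane numbering is used throughout (decalin C1–C10, C11 on C9). α is the face of H-5 and β is the face of the C10 methyl group. C8 stays epimerisable until step 5 and is drawn in the configuration expected to dominate; either epimer serves.

Step 1
Reactants: 1 (R)-(−)-carvone
Product: 3 (5R,6S)-6-methylcarvone, via lithium dienolate 2 (not isolated)
Conditions: LDA (1.05 equiv), THF, −78 °C; MeI, −78→0 °C
Reagents that add atoms: iodomethane, CI
Why: Kinetic deprotonation at the α′-CH2 gives the cross-conjugated dienolate, and enolate alkylation takes place anti to the neighbouring isopropenyl group; this installs the future C8 methyl carbon, whose configuration is erased in step 5.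

Step 2
Reactants: 3 (5R,6S)-6-methylcarvone; 4 methyl isobutyrate; 5 phenyl vinyl sulfone
Product: 9 2α-phenylsulfonyl-7α-isopropenyl-11-nordrimane-3,9-dione, via lithium ester enolate 6 (not isolated), via ring-B lithium enolate 7 (not isolated), via sulfonyl carbanion 8 (not isolated)
Conditions: 4, LDA (1.05 equiv), THF, −78 °C; DMPU, then 3, −78→−10 °C; 5 (1.0 equiv, slow addition), −78→25 °C, 12 h; 1 M HCl
Reagents that add atoms: none
Why: Enolate 6 adds 1,4 to enone 3 at C5 by axial attack anti to the C7 isopropenyl group, the tetrasubstituted C9–C10 enolate 7 then adds to the unhindered CH2 terminus of 5 on the face opposite the bulky C5 substituent (which sets the C10 quaternary centre and hence the trans ring fusion), and the α-sulfonyl carbanion 8 attacks the C3 ester carbonyl and expels methoxide. The closest known reaction type is the sequential Michael–Michael–ring-closure (MIMIRC) annulation, ended here by a Dieckmann-type acylation of a sulfonyl carbanion. Ring A closes in a 6-exo-trig mode through a chair in which the C1 and C4 arms are both equatorial on ring B. C5 is controlled by the carvone stereocentre, C10 is controlled by C5, and C2 is a labile centre that settles equatorial and is deleted in step 3. The step needs 1,4- over 1,2-addition (secured by the α,α-disubstituted enolate, DMPU and warming, which let the 1,2-adduct revert), ordered addition so that 6 never meets 5, and a driving force against proton shuffling to C8. That driving force exists because every earlier stage is reversible or can be re-entered by proton transfer, whereas the β-keto sulfone is deprotonated by the released methoxide and is the only thermodynamic sink; the alternative Claisen closure from C8 gives a non-enolisable diketone that reverts.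

Step 3
Reactants: 9 2α-phenylsulfonyl-7α-isopropenyl-11-nordrimane-3,9-dione
Product: 10 7α-isopropenyl-11-nordrimane-3,9-dione
Conditions: SmI2 (2.5 equiv), THF–MeOH, −78 °C
Reagents that add atoms: none
Why: Reductive desulfonylation of a β-keto sulfone: two single-electron transfers from divalent samarium cleave the activated C2–S bond through the samarium enolate, which methanol protonates, while the isolated C9 ketone and the alkene do not react at this temperature.

Step 4
Reactants: 10 7α-isopropenyl-11-nordrimane-3,9-dione
Product: 11 3β-hydroxy-7α-isopropenyl-11-nordriman-9-one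
Conditions: NaBH4, MeOH–CH2Cl2, −78→−40 °C
Reagents that add atoms: none
Why: Chemo- and diastereoselective borohydride reduction: C9 is screened by the C10 quaternary centre, the C8 methyl group and the axial C7 isopropenyl group, so hydride reaches only C3, and it does so along the axial α trajectory (the β face carries the axial 4β and 10β methyl groups), which gives the equatorial 3β-alcohol.

Step 5
Reactants: 11 3β-hydroxy-7α-isopropenyl-11-nordriman-9-one
Product: 14 3β-hydroxy-11-nordrim-7-en-9-one, via methoxy hydroperoxide 12 (not isolated), via deconjugated Δ6-enone 13 (not isolated)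
Conditions: O3, MeOH–CH2Cl2, −78 °C; FeSO4·7H2O, Cu(OAc)2·H2O, −20→25 °C; DBU (0.2 equiv), CH2Cl2, 25 °C
Reagents that add atoms: none
Why: Oxidative dealkenylation: Criegee ozonolysis in methanol gives the α-methoxy hydroperoxide, divalent iron reduces its O–O bond, the alkoxy radical loses methyl acetate by β-scission, divalent copper oxidises the C7 radical to an alkene, and DBU funnels both alkene regioisomers and both C8 epimers into the conjugated trisubstituted enone.

Step 6
Reactants: 14 3β-hydroxy-11-nordrim-7-en-9-one
Product: 16 drima-7,9(11)-dien-3β-ol, via β-hydroxysilane 15 (not isolated)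
Conditions: Me3SiCH2Li (3 equiv), THF, −78→0 °C; AcOH–THF–H2O, 25 °C
Reagents that add atoms: (trimethylsilyl)methyllithium, [Li]C[Si](C)(C)C
Why: Peterson olefination: the small, hard carbanion adds 1,2 to the hindered enone from the open α face, and the tertiary allylic β-hydroxysilane loses trimethylsilanol on mild acid treatment, which can only give the exocyclic C9=C11 methylene group because C10 is quaternary.

Step 7
Reactants: 16 drima-7,9(11)-dien-3β-ol
Product: 18 drim-7-ene-3β,11-diol, via B-alkyl-9-BBN adduct 17 (not isolated)
Conditions: 9-BBN (2.5 equiv), THF, 0→40 °C; NaOH, H2O2, 0→25 °C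
Reagents that add atoms: hydrogen peroxide, OO
Why: Hydroboration–oxidation: 9-BBN selects the 1,1-disubstituted C9=C11 bond over the trisubstituted ring alkene, places boron on C11 and delivers hydrogen to C9 from the α face opposite the axial C10 methyl group, which sets the 9α-H (equatorial C11) configuration; the oxidation proceeds with retention.

Step 8
Reactants: 18 drim-7-ene-3β,11-diol
Product: 19 drimane-3β,8α,11-triol
Conditions: Co(acac)2 (20 mol%), PhSiH3, O2 (1 atm), THF–i-PrOH, 25 °C
Reagents that add atoms: dioxygen, O=O
Why: Mukaiyama hydration: hydrogen-atom transfer from a cobalt hydride to C7 gives the tertiary C8 radical (Markovnikov), and dioxygen is captured on the α face because the β face is blocked by the syn-axial C10 methyl group, which gives the 8α-alcohol with the 8β (axial) methyl group.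

Step 9
Reactants: 19 drimane-3β,8α,11-triol
Product: 20 11-(phenylthio)drimane-3β,8α-diol
Conditions: PhSSPh, n-Bu3P, pyridine, 25→50 °C
Reagents that add atoms: diphenyl disulfide, c1ccc(cc1)SSc1ccccc1
Why: Hata-type sulfenylation (a Mitsunobu-like SN2 displacement through an alkoxyphosphonium ion): only the primary C11 hydroxyl can be activated and displaced, since the neopentylic secondary 3-OH and the tertiary 8-OH cannot undergo backside attack.

Step 10
Reactants: 20 11-(phenylthio)drimane-3β,8α-diol
Product: 21 11-(phenylsulfonyl)drimane-3β,8α-diol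
Conditions: 30% H2O2, (NH4)6Mo7O24·4H2O (5 mol%), EtOH, 0→25 °C
Reagents that add atoms: hydrogen peroxide, OO
Why: Molybdate-catalysed peroxide oxidation of a sulfide to the sulfone; the molecule holds no alkene at this stage and the alcohols are inert.

Step 11
Reactants: 21 11-(phenylsulfonyl)drimane-3β,8α-diol; 22 (2E,6E)-farnesyl bromide
Product: 24 11-phenylsulfonyl derivative of the target (C11 epimers), via trilithiated sulfone 23 (not isolated)
Conditions: n-BuLi (3.1 equiv), THF–DMPU, −78→−20 °C; 22, −78→0 °C; H2O
Reagents that add atoms: none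
Why: Alkylation of an α-sulfonyl carbanion with an allylic bromide (SN2 at the primary carbon, so that the E geometry of commercial farnesyl bromide is kept); the two lithium alkoxides are far less nucleophilic at low temperature, and the new C11 centre is removed in step 12.

Step 12
Reactants: 24 11-phenylsulfonyl derivative of the target (C11 epimers)
Product: 25 target diol CID57401582
Conditions: Mg turnings, MeOH, 25→50 °C
Reagents that add atoms: none
Why: Reductive desulfonylation by electron transfer from magnesium in methanol; isolated trisubstituted alkenes and alcohols are not reduced, the 8-hydroxyl group stands γ to the sulfone so that no Julia-type elimination can occur, and no stereocentre is touched.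

Compound list
1 | (R)-(−)-carvone | O=C1C(C)=CC[C@@H](C(C)=C)C1 | starting material
2 | lithium cross-conjugated dienolate of carvone | [Li+].[O-]C1=C[C@H](C(C)=C)CC=C1C | intermediate
3 | (5R,6S)-2,6-dimethyl-5-(prop-1-en-2-yl)cyclohex-2-en-1-one (trans-6-methylcarvone) | O=C1C(C)=CC[C@@H](C(C)=C)[C@@H]1C | intermediate
4 | methyl isobutyrate | COC(=O)C(C)C | starting material
5 | phenyl vinyl sulfone | C=CS(=O)(=O)c1ccccc1 | starting material
6 | lithium enolate of methyl isobutyrate | [Li+].[O-]C(OC)=C(C)C | intermediate
7 | lithium C9–C10 enolate of the first Michael adduct (C4 unit β on C5, isopropenyl α on C7) | [Li+].COC(=O)C(C)(C)[C@@H]1C[C@@H](C(C)=C)[C@H](C)C([O-])=C1C | intermediate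
8 | lithium α-sulfonyl carbanion of the second Michael adduct (10β-methyl, C1 arm α) | [Li+].COC(=O)C(C)(C)[C@@H]1C[C@@H](C(C)=C)[C@H](C)C(=O)[C@@]1(C)C[CH-]S(=O)(=O)c2ccccc2 | intermediate
9 | 2α-phenylsulfonyl-7α-isopropenyl-11-nordrimane-3,9-dione (trans-decalin, 5α-H, 10β-CH3, 8α-CH3) | O=C1[C@@]2(C)C[C@@H](S(=O)(=O)c3ccccc3)C(=O)C(C)(C)[C@@H]2C[C@@H](C(C)=C)[C@H]1C | intermediate
10 | 7α-isopropenyl-11-nordrimane-3,9-dione | O=C1[C@@]2(C)CCC(=O)C(C)(C)[C@@H]2C[C@@H](C(C)=C)[C@H]1C | intermediate
11 | 3β-hydroxy-7α-isopropenyl-11-nordriman-9-one | O=C1[C@@]2(C)CC[C@H](O)C(C)(C)[C@@H]2C[C@@H](C(C)=C)[C@H]1C | intermediate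
12 | 7α-(1-hydroperoxy-1-methoxyethyl)-3β-hydroxy-11-nordriman-9-one (epimers at the peroxyketal carbon) | O=C1[C@@]2(C)CC[C@H](O)C(C)(C)[C@@H]2C[C@@H](C(C)(OC)OO)[C@H]1C | intermediate
13 | 3β-hydroxy-11-nordrim-6-en-9-one | O=C1[C@@]2(C)CC[C@H](O)C(C)(C)[C@@H]2C=C[C@H]1C | intermediate
14 | 3β-hydroxy-11-nordrim-7-en-9-one | O=C1[C@@]2(C)CC[C@H](O)C(C)(C)[C@@H]2CC=C1C | intermediate
15 | 9α-(trimethylsilylmethyl)-11-nordrim-7-ene-3β,9β-diol | C[Si](C)(C)C[C@@]1(O)[C@@]2(C)CC[C@H](O)C(C)(C)[C@@H]2CC=C1C | intermediate
16 | drima-7,9(11)-dien-3β-ol | C=C1[C@@]2(C)CC[C@H](O)C(C)(C)[C@@H]2CC=C1C | intermediate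
17 | 11-(9-borabicyclo[3.3.1]nonan-9-yl)drim-7-en-3β-ol (9α-H; drawn with the 3-OH free) | B1(C2CCCC1CCC2)C[C@@H]3[C@@]4(C)CC[C@H](O)C(C)(C)[C@@H]4CC=C3C | intermediate
18 | drim-7-ene-3β,11-diol (3β-hydroxydrimenol) | OC[C@@H]1[C@@]2(C)CC[C@H](O)C(C)(C)[C@@H]2CC=C1C | intermediate
19 | drimane-3β,8α,11-triol | OC[C@@H]1[C@@]2(C)CC[C@H](O)C(C)(C)[C@@H]2CC[C@@]1(C)O | intermediate
20 | 11-(phenylthio)drimane-3β,8α-diol | c3ccccc3SC[C@@H]1[C@@]2(C)CC[C@H](O)C(C)(C)[C@@H]2CC[C@@]1(C)O | intermediate
21 | 11-(phenylsulfonyl)drimane-3β,8α-diol | O=S(=O)(c3ccccc3)C[C@@H]1[C@@]2(C)CC[C@H](O)C(C)(C)[C@@H]2CC[C@@]1(C)O | intermediate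
22 | (2E,6E)-farnesyl bromide | CC(C)=CCC/C(C)=C/CC/C(C)=C/CBr | starting material
23 | trilithio derivative of 21 (3-O, 8-O, C11) | [Li+].[Li+].[Li+].O=S(=O)(c3ccccc3)[CH-][C@@H]1[C@@]2(C)CC[C@H]([O-])C(C)(C)[C@@H]2CC[C@@]1(C)[O-] | intermediate
24 | 11-phenylsulfonyl-3β,8α-dihydroxypolypoda-13E,17E,21-triene (C11 epimers) | CC(C)=CCC/C(C)=C/CC/C(C)=C/CC(S(=O)(=O)c3ccccc3)[C@@H]1[C@@]2(C)CC[C@H](O)C(C)(C)[C@@H]2CC[C@@]1(C)O | intermediate
25 | 3β,8α-dihydroxypolypoda-13E,17E,21-triene (CID57401582) | CC(C)=CCC/C(C)=C/CC/C(C)=C/CC[C@@H]1[C@@]2(C)CC[C@H](O)C(C)(C)[C@@H]2CC[C@@]1(C)O | target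

Total step count: 12. Longest linear sequence: 12 (1 → 25).

Steps most likely to fail

Step 2. The ester enolate may add 1,2 or simply abstract the C8 proton of the enone. The vinyl sulfone may oligomerise, or the sequence may stall before ring closure. The fallback sets out from 3 and comes back at 9, replacing the basic one-flask cascade by three separate, individually known reactions.
- A Lewis-acid Mukaiyama–Michael addition of commercial 1-methoxy-2-methyl-1-(trimethylsiloxy)propene to 3 (TMSOTf, 10 mol%, CH2Cl2, −78 °C) should give the silyl enol ether F1.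
- MeLi unmasks the regiodefined lithium enolate 7, which is added to 5 and quenched cold to give the open keto ester sulfone F2.
- KOt-Bu (2 equiv, THF, 0→25 °C) then closes ring A between C2 and C3 to give 9.

Step 5. Oxidation of the C7 radical by divalent copper may be slow compared with hydrogen-atom capture, or may give alkene mixtures that resist conjugation. The fallback sets out from 11 and comes back at 14, separating C–C cleavage from dehydrogenation.
- The same ozonolysis to 12 is followed by FeSO4·7H2O and PhSH, a reductive dealkenylation that should give the saturated ketone F3.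
- LDA (2.2 equiv) and TMSCl convert F3 into the bis-silyl compound F4.
- Saegusa–Ito oxidation with Pd(OAc)2 in MeCN and an acidic work-up should give 14.

Step 8. Capture of dioxygen by the planar C8 radical may show poor facial selectivity, or the radical may simply be reduced. The fallback sets out from 18 and comes back at 19, replacing the radical hydration by a polar sequence.
- mCPBA should epoxidise the ring alkene from the α face to give the epoxide F5.
- LiAlH4 opens F5 at the less substituted C7, leaving the oxygen on C8 with its α configuration.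

Further compounds
F1 | step 2 | trimethylsilyl enol ether of the first Michael adduct | COC(=O)C(C)(C)[C@@H]1C[C@@H](C(C)=C)[C@H](C)C(O[Si](C)(C)C)=C1C
F2 | step 2 | open keto ester sulfone (10β-methyl, 2-phenylsulfonylethyl arm α) | COC(=O)C(C)(C)[C@@H]1C[C@@H](C(C)=C)[C@H](C)C(=O)[C@@]1(C)CCS(=O)(=O)c2ccccc2
F3 | step 5 | 3β-hydroxy-11-nordriman-9-one (8α-methyl) | O=C1[C@@]2(C)CC[C@H](O)C(C)(C)[C@@H]2CC[C@H]1C
F4 | step 5 | 3β,9-bis(trimethylsilyloxy)-11-nordrim-8-ene | C[Si](C)(C)OC=1[C@@]2(C)CC[C@H](O[Si](C)(C)C)C(C)(C)[C@@H]2CCC=1C
F5 | step 8 | 7α,8α-epoxydrimane-3β,11-diol | OC[C@@H]1[C@@]2(C)CC[C@H](O)C(C)(C)[C@@H]2C[C@H]3O[C@@]13C
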